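**Plan**
Retrosynthesis: the C12′ ketone is unmasked last; before that, N1–C8a and C4–C4a are cut together. The benzo ring (C4a, C5–C8, C8a) carries no substituent, so it leaves as symmetrical benzyne, and N1, C2 (with the chain C1′–C13′), C3 (with OMe) and C4 remain as one acyclic β-enamino ester.
That ester is cut at N1–C2 (ammonia), C2–C3 (lithiated methyl methoxyacetate plus a C14 ketal acid) and C10′–C11′ (acetoacetate plus methyl 11-bromoundecanoate).
Forward: the chain is joined first (C10′–C11′, then C2–C3, then N1–C2); the pyridone ring is the only ring made, closed onto the benzyne-derived ring in step 5; the dioxolane is removed last.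
Stereochemistry: the target has no stereocentre; the one stereo element on the way, the enamine geometry of 12 (NH2 cis to CO2Me, held by a hydrogen bond), disappears on aromatisation.

Key step: step 5

Remark: the target is achiral, so no enantiocontrol is required; it is treated as the 4(1H)-quinolone tautomer, and the stereocentres of 3, 4 and 11 are racemic and are erased later.

**Step 1**
Reactants: 1 methyl acetoacetate; 2 methyl 11-bromoundecanoate
Product: 5 13-oxotetradecanoic acid, via dimethyl 2-acetyltridecanedioate 3 (not isolated), via 2-acetyltridecanedioic acid 4 (not isolated)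
Conditions: 1 (1.5 equiv), NaOMe (1.5 equiv), MeOH, reflux; then 2 M aq. NaOH, rt to 50 °C; then H2SO4 to pH 1, 80 °C
Reagents that add atoms: sodium hydroxide, [Na+].[OH-]
Why: acetoacetic ester synthesis, in which SN2 C-alkylation of the stabilised enolate by the primary bromide is followed by saponification of both esters and decarboxylation of the β-keto acid through its cyclic transition state, the surplus of 1 being degraded to volatile products in the hydrolysis stage.

**Step 2**
Reactants: 5 13-oxotetradecanoic acid
Product: 7 12-(2-methyl-1,3-dioxolan-2-yl)dodecanoic acid, via 2-hydroxyethyl 12-(2-methyl-1,3-dioxolan-2-yl)dodecanoate 6 (not isolated)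
Conditions: HO(CH2)2OH (5 equiv), p-TsOH·H2O (5 mol %), toluene, Dean–Stark, reflux; then NaOH, MeOH–H2O, 50 °C; then 1 M HCl to pH 5, 0 °C, Et2O extraction
Reagents that add atoms: ethylene glycol, OCCO; sodium hydroxide, [Na+].[OH-]
Why: acid-catalysed ketalisation with azeotropic removal of water also esterifies the carboxyl group with the diol, and the following saponification returns the acid while the dioxolane, inert to base, survives because the carboxylate is acidified only to pH 5 in the cold.

**Step 3**
Reactants: 7 12-(2-methyl-1,3-dioxolan-2-yl)dodecanoic acid; 8 methyl methoxyacetate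
Product: 11 methyl 2-methoxy-14-(2-methyl-1,3-dioxolan-2-yl)-3-oxotetradecanoate (racemic), via 1-[12-(2-methyl-1,3-dioxolan-2-yl)dodecanoyl]-1H-imidazole 9 (not isolated), via lithium (E)-1,2-dimethoxyethen-1-olate 10 (not isolated)
Conditions: 7, CDI (1.1 equiv), THF, rt (gives 9); 8 (3.2 equiv), LDA (3.2 equiv), THF, −78 °C (gives 10); 9 added to 10, −78 to −40 °C; aq. NH4Cl
Reagents that add atoms: none
Why: Claisen-type C-acylation of a lithium ester enolate by an acyl imidazolide, in which the neutral CDI activation spares the ketal, three equivalents of enolate cover the imidazole N–H, the acylation and the deprotonation of the β-keto ester formed, and the low temperature holds back self-condensation of the enolate.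

**Step 4**
Reactants: 11 methyl 2-methoxy-14-(2-methyl-1,3-dioxolan-2-yl)-3-oxotetradecanoate
Product: 12 methyl (2E)-3-amino-2-methoxy-14-(2-methyl-1,3-dioxolan-2-yl)tetradec-2-enoate (amino group cis to the ester)
Conditions: NH4OAc (10 equiv), MeOH, 4 Å MS, 50 °C
Reagents that add atoms: ammonium acetate, CC(=O)[O-].[NH4+]
Why: condensation of a β-keto ester with ammonia to the vinylogous carbamate (enamine formation), in which the isomers equilibrate through the imine tautomer and the N–H···O=C hydrogen bond makes the isomer with the amino group cis to the ester the thermodynamic product, while the near-neutral buffer leaves the dioxolane intact.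

**Step 5**
Reactants: 12 methyl (2E)-3-amino-2-methoxy-14-(2-methyl-1,3-dioxolan-2-yl)tetradec-2-enoate; 13 2-(trimethylsilyl)phenyl trifluoromethanesulfonate
Product: 15 3-methoxy-2-[11-(2-methyl-1,3-dioxolan-2-yl)undecyl]quinolin-4(1H)-one, via benzyne 14 (not isolated)
Conditions: 12 (1.2 equiv), 13 (1.0 equiv), dried CsF (3 equiv), THF, 65 °C, N2
Reagents that add atoms: none
Why: Proposed new method: fluoride attacks the silicon of 13 and 1,2-elimination of triflate releases benzyne 14; the enamine nitrogen of 12 adds to it (N1–C8a), the ortho aryl anion so formed attacks the ester carbonyl held cis to nitrogen by the N–H···O=C hydrogen bond (C4–C4a), methoxide leaves and loss of a proton from nitrogen gives the 4(1H)-quinolone. The closest known reaction type is the fluoride-induced aryne annulation of 2-aminobenzoates to acridones (N-arylation, then acylation of the aryl anion by the neighbouring ester); 12 offers the same N–C=C–CO2Me array as an acyclic vinylogous carbamate, a partner on which this annulation has not been shown. The pyridone ring closes by 6-exo-trig attack of the aryl carbanion on the ester carbonyl, and no stereocentre is formed. The step needs attack at nitrogen rather than carbon and a single arylation: the carbon that becomes C3 (C2 of 12) is already fully substituted by methoxy and ester, so C-arylation, ene and [2+2] modes would have to build a quaternary centre, and the chelated geometry puts the ester within reach of the aryl anion, whose protonation in aprotic THF needs an external proton shuttle. Precursor 13 is the limiting reagent and benzyne is released slowly from sparingly soluble CsF, which protects the N–H of 15 from a second arylation; benzyne is symmetrical, so no regiochemistry arises.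

**Step 6**
Reactants: 15 3-methoxy-2-[11-(2-methyl-1,3-dioxolan-2-yl)undecyl]quinolin-4(1H)-one
Product: 16 3-methoxy-2-(12-oxotridecyl)quinolin-4(1H)-one
Conditions: 1 M aq. HCl, THF, rt; NaHCO3 work-up
Reagents that add atoms: water, O
Why: acid-catalysed hydrolysis of the dioxolane through the oxocarbenium ion frees the C12′ ketone, while the quinolone core and its 3-methoxy group are inert to dilute acid.

**Compound list**
1 | methyl acetoacetate (methyl 3-oxobutanoate) | COC(=O)CC(C)=O | starting material
2 | methyl 11-bromoundecanoate | COC(=O)CCCCCCCCCCBr | starting material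
3 | dimethyl 2-acetyltridecanedioate (racemic) | COC(=O)C(C(C)=O)CCCCCCCCCCC(=O)OC | intermediate (not isolated)
4 | 2-acetyltridecanedioic acid (racemic) | OC(=O)C(C(C)=O)CCCCCCCCCCC(=O)O | intermediate (not isolated)
5 | 13-oxotetradecanoic acid | CC(=O)CCCCCCCCCCCC(=O)O | intermediate
6 | 2-hydroxyethyl 12-(2-methyl-1,3-dioxolan-2-yl)dodecanoate | OCCOC(=O)CCCCCCCCCCCC1(C)OCCO1 | intermediate (not isolated)
7 | 12-(2-methyl-1,3-dioxolan-2-yl)dodecanoic acid | OC(=O)CCCCCCCCCCCC1(C)OCCO1 | intermediate
8 | methyl methoxyacetate | COCC(=O)OC | starting material
9 | 1-[12-(2-methyl-1,3-dioxolan-2-yl)dodecanoyl]-1H-imidazole | O=C(n1ccnc1)CCCCCCCCCCCC2(C)OCCO2 | intermediate (not isolated)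
10 | lithium (E)-1,2-dimethoxyethen-1-olate (OLi cis to the 2-methoxy group, chelated; the geometry is of no consequence) | [Li]O/C(OC)=C\OC | intermediate (not isolated)
11 | methyl 2-methoxy-14-(2-methyl-1,3-dioxolan-2-yl)-3-oxotetradecanoate (racemic) | COC(=O)C(OC)C(=O)CCCCCCCCCCCC1(C)OCCO1 | intermediate
12 | methyl (2E)-3-amino-2-methoxy-14-(2-methyl-1,3-dioxolan-2-yl)tetradec-2-enoate (amino cis to ester) | COC(=O)/C(OC)=C(\N)CCCCCCCCCCCC1(C)OCCO1 | intermediate
13 | 2-(trimethylsilyl)phenyl trifluoromethanesulfonate | C[Si](C)(C)c1ccccc1OS(=O)(=O)C(F)(F)F | starting material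
14 | benzyne (1,2-didehydrobenzene) | C1#CC=CC=C1 | intermediate (not isolated)
15 | 3-methoxy-2-[11-(2-methyl-1,3-dioxolan-2-yl)undecyl]quinolin-4(1H)-one | COc1c(CCCCCCCCCCCC3(C)OCCO3)[nH]c2ccccc2c1=O | intermediate
16 | 3-methoxy-2-(12-oxotridecyl)quinolin-4(1H)-one | COc1c(CCCCCCCCCCCC(C)=O)[nH]c2ccccc2c1=O | target

**Summary**
Total step count: 6. Longest linear sequence: 6 steps (1 and 2 to 16); 8 and 13 enter as commercial materials.

Steps most likely to fail:

1. Step 5 (proposed new method). Benzyne may be attacked by the enamine carbon instead of nitrogen (C-arylation or formal [2+2] insertion). The aryl anion may also be protonated before it reaches the ester, or the quinolone N–H may be arylated a second time. The fallback sets out from β-keto ester 11 and returns at 15. Acid-catalysed condensation of 11 with aniline (cat. AcOH, 4 Å MS, benzene, 40 °C) should give methyl (2E)-2-methoxy-14-(2-methyl-1,3-dioxolan-2-yl)-3-(phenylamino)tetradec-2-enoate F1. Conrad–Limpach thermal cyclisation of F1 (Ph2O, 250 °C, short contact time) should close C4–C4a with loss of methanol and give 15. The benzo ring then comes from aniline, and both reactions are classical.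

2. Step 3. Self-condensation of the α-methoxy ester enolate and proton transfers that consume it may stall the acylation, or the enolate may be acylated at oxygen. The fallback sets out from acyl imidazolide 9 (made from 7 as in step 3) and returns at 11. Reduction of 9 with DIBAL-H (CH2Cl2, −78 °C) should give 12-(2-methyl-1,3-dioxolan-2-yl)dodecanal F2. Aldol addition of enolate 10 (1.2 equiv, THF, −78 °C) to this much more reactive electrophile should give methyl 3-hydroxy-2-methoxy-14-(2-methyl-1,3-dioxolan-2-yl)tetradecanoate F3 as a mixture of diastereomers, which is of no consequence. Dess–Martin oxidation (NaHCO3-buffered, CH2Cl2) should then give 11.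

3. Step 4. Condensation at the hindered, α-oxygenated ketone may stay incomplete, ammonia may attack the activated ester, and the enamine may revert by hydrolysis during purification. The fallback sets out from acyl imidazolide 9 and returns at 12, bypassing 11. Ammonia in THF should convert 9 into 12-(2-methyl-1,3-dioxolan-2-yl)dodecanamide F4. Dehydration (TFAA, pyridine, 0 °C) should give 12-(2-methyl-1,3-dioxolan-2-yl)dodecanenitrile F5. Addition of enolate 10 to the nitrile (ester enolate–nitrile condensation, the base-mediated counterpart of the Blaise reaction; THF, −78 to 0 °C) forms C2–C3 and delivers the amino group at once, so 12 should result directly after aqueous work-up.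

**Further compounds**
F1 | step 5 | methyl (2E)-2-methoxy-14-(2-methyl-1,3-dioxolan-2-yl)-3-(phenylamino)tetradec-2-enoate | COC(=O)/C(OC)=C(\Nc1ccccc1)CCCCCCCCCCCC2(C)OCCO2
F2 | step 3 | 12-(2-methyl-1,3-dioxolan-2-yl)dodecanal | O=CCCCCCCCCCCCC1(C)OCCO1
F3 | step 3 | methyl 3-hydroxy-2-methoxy-14-(2-methyl-1,3-dioxolan-2-yl)tetradecanoate (racemic mixture of diastereomers) | COC(=O)C(OC)C(O)CCCCCCCCCCCC1(C)OCCO1
F4 | step 4 | 12-(2-methyl-1,3-dioxolan-2-yl)dodecanamide | NC(=O)CCCCCCCCCCCC1(C)OCCO1
F5 | step 4 | 12-(2-methyl-1,3-dioxolan-2-yl)dodecanenitrile | N#CCCCCCCCCCCCC1(C)OCCO1
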